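The run lasts 20 h, and the question is what stands of a species that lives for seconds.

in all of them: first nucleophile 0.0600 M; second nucleophile 0.130 M; time 20 h

|  | substrate |
|---|---|
| north-east | 0.025 M |
| north-west | 0.050 M |
| south | 0.10 M |

    second nucleophile + intermediate → other capture product (k1 = 0.56 M⁻¹ s⁻¹)
    target ⇌ isomer of the product (K2 = 0.59, k2 = 4.7 × 10⁻⁵ s⁻¹)
    substrate → intermediate (k3 = 4.1 × 10⁻⁵ s⁻¹)
    target → over-reaction product (k4 = 4.5 × 10⁻⁸ s⁻¹)
    first nucleophile + intermediate ⇌ target (K5 = 7.6 M⁻¹, k5 = 0.63 M⁻¹ s⁻¹)

- [intermediate] at the end for north-east, north-west, south, in this order
- how the row runs (falls, then rises / rises all the way / rises, then falls / hardly changes / falls all the way)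

- "hardly changes" means that all values lie within two and a half points (for a concentration: within two and a half percent of the largest)
- run time (north-east): 20 h

How much substrate is left at the end? Its decay is first-order, so the fraction left after the run is 5.22%, and no charge enters that figure.

Can the intermediate pile up? With the second nucleophile at its charge, capture is pseudo-first-order with a half-life of 9.52 s, against 4.70 h for the substrate. So the substrate's decay is the rate-limiting step, and the intermediate sits in a steady state. Target returns the intermediate with a half-life of 8.36 s, also short against the substrate's, so the first nucleophile's step is taken to carry no lasting net flow. Making then equals capture, and the level follows from one constant, the holding constant h, the rate constant of making over that of capture, 7.32 × 10⁻⁵ M: c(intermediate) = h × c(substrate) / c(second nucleophile).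

How does that ratio drift with the charge? The numerator grows with the charge, while c(second nucleophile) is reckoned as its charge less the substrate that has gone, which counts the small amounts held as target, isomer of the product and intermediate as captured. At the end that reckoning leaves 0.106 M in north-east, 0.0826 M in north-west and 0.0352 M in south. My reckoning therefore gives 8.99 × 10⁻⁷ M, 2.31 × 10⁻⁶ M and 1.09 × 10⁻⁵ M, a row that climbs. From north-east to south the charge grows 4.00-fold and the reckoned level 12.1-fold.

The forecast gives 9.000 × 10⁻⁷ M, 2.300 × 10⁻⁶ M and 1.090 × 10⁻⁵ M, a row that rises all the way, and holds that “the reversible first-nucleophile adduct only buffers it”.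

The simulation gives 9.01 × 10⁻⁷ M, 2.32 × 10⁻⁶ M and 1.09 × 10⁻⁵ M, and the row rises all the way, so the forecast is right within the tolerance. In north-east the intermediate has a half-life by capture of 0.17 min at 4.35 h, short against the 20 h of the run. Its making over its using up in north-east reads 0.999 at 4.35 h and 0.999 at 20.0 h. In south at 10.0 h, 22.9% of the charged substrate and 40.7% of the second nucleophile's charge stand, so h gives 3.16 × 10⁻⁵ M, and the flask holds 3.17 × 10⁻⁵ M.

(All constants are made up; the run is a simulation.)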